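## Retrosynthetic overview
1. Enabling feature: in ring A, C4 carries both oxygenated one-carbon arms and is a latent β-keto ester enolate. C10, the methyl-bearing ring-fusion carbon, is a latent tertiary cation. The two stand 1,3 across C5, so ring A is a disguised donor–acceptor cyclopropane C4–C5–C10. This corresponds to a bicyclo[3.1.0]hexan-2-one whose five-membered ring is C4–C3–C2–C1–C10.
2. Key disconnection: re-make the non-target bond C4–C10 and cut C9–C10. In the forward sense, breaking C4–C10 enlarges the five-membered ring to ring A (C5 is taken up), while a C8=C9 allylsilane closes ring B and leaves the C8=C17 methylene.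
3. The bicycle comes from an acyclic α-diazo-β-keto ester by enantioselective intramolecular cyclopropanation of the E C10=C5 alkene. This sets C5, the only stereocentre that must be carried into the key step.
4. The acyclic tetraene is assembled from pent-4-yn-1-ol. A Johnson–Claisen rearrangement makes C10=C5. Carbocupration/allylation makes C8=C9 and brings in C17–Si and the complete dienyl side chain.
5. Ring order: cyclopropane and five-membered ring form together, then ring A (five to six) and ring B form together. Endgame: C18 by aldol with formaldehyde at C4, removal of the C3 oxygen, ester reduction, acetylation.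

Key step: step 10

Remark: labdane numbering is used throughout (ring A = C1–C5 and C10, ring B = C5–C10, C11–C16 side chain, C17 exocyclic methylene, C18 and C19 on C4, C20 angular methyl). The target belongs to the ent-labdane series.
Assumption: the sense of induction of the copper–bis(oxazoline) catalyst can be chosen through the ligand antipode, so the antipode that gives the drawn enantiomer is used.

## Route

Step 1
Reactants: 1 pent-4-yn-1-ol
Product: 2 pent-4-ynal
Conditions: TEMPO (cat.), PhI(OAc)2, CH2Cl2, rt
Reagents that add atoms: none
Why: TEMPO/oxoammonium oxidation of a primary alcohol stops at the aldehyde and does not touch the terminal alkyne, and no stereocentre is involved.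

Step 2
Reactants: 2 pent-4-ynal
Product: 3 (±)-2-methylhept-1-en-6-yn-3-ol
Conditions: isopropenylmagnesium bromide, THF, −78 → 0 °C; aq. NH4Cl
Reagents that add atoms: isopropenylmagnesium bromide C=C(C)[Mg]Br
Why: Grignard 1,2-addition to the aldehyde is far faster at low temperature than deprotonation of the alkyne, and the new carbinol centre may be racemic because step 3 erases it.

Step 3
Reactants: 3 (±)-2-methylhept-1-en-6-yn-3-ol
Product: 5 methyl (4E)-4-methylnon-4-en-8-ynoate, via mixed ketene acetal 4 (not isolated)
Conditions: MeC(OMe)3, EtCO2H (cat.), 110 → 135 °C, MeOH distilled off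
Reagents that add atoms: trimethyl orthoacetate COC(C)(OC)OC
Why: Johnson–Claisen rearrangement: the mixed ketene acetal rearranges through a chair with the butynyl chain pseudo-equatorial, which should give the E trisubstituted C10=C5 alkene and adds C1, C2 and C3 at the ester level.

Step 4
Reactants: 6 (2E)-3-methylpent-2-en-4-yn-1-ol
Product: 7 (2E)-3-methylpenta-2,4-dien-1-ol
Conditions: H2 (1 atm, one equivalent taken up), Pd/CaCO3 poisoned with Pb(OAc)2, quinoline, EtOAc, 0 °C → rt
Reagents that add atoms: none
Why: Semihydrogenation of a terminal alkyne on lead-poisoned palladium should stop at the vinyl group and leaves the E trisubstituted alkene as it is.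

Step 5
Reactants: 7 (2E)-3-methylpenta-2,4-dien-1-ol
Product: 8 (3E)-5-bromo-3-methylpenta-1,3-diene
Conditions: PBr3, Et2O, −20 → 0 °C, used crude
Reagents that add atoms: phosphorus tribromide BrP(Br)Br
Why: SN2 bromination of a primary allylic alcohol with PBr3 at low temperature keeps the E geometry, and because the 3-methylpentadienyl unit is the same from both ends an allylic shift to the far terminus would not change the constitution.

Step 6
Reactants: 5 methyl (4E)-4-methylnon-4-en-8-ynoate; 8 (3E)-5-bromo-3-methylpenta-1,3-diene
Product: 10 methyl (4E,8Z,11E)-4,12-dimethyl-8-[(trimethylsilyl)methyl]tetradeca-4,8,11,13-tetraenoate, via alkenylcopper 9 (not isolated)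
Conditions: Me3SiCH2MgCl, CuBr·SMe2 (slight excess over the Grignard reagent), Et2O/Me2S, −40 → 0 °C; then 8, DMPU, P(OEt)3, −30 °C → rt
Reagents that add atoms: (trimethylsilyl)methylmagnesium chloride C[Si](C)(C)C[Mg]Cl
Why: Carbocupration of a terminal alkyne (syn addition, copper at the terminal carbon) followed by stereoretentive allylation of the alkenylcopper should fix the C8=C9 geometry with C7 and C11 trans and brings in C17–Si and the whole side chain at once, while organocopper reagents leave the ester alone.

Step 7
Reactants: 10 methyl (4E,8Z,11E)-4,12-dimethyl-8-[(trimethylsilyl)methyl]tetradeca-4,8,11,13-tetraenoate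
Product: 11 (4E,8Z,11E)-4,12-dimethyl-8-[(trimethylsilyl)methyl]tetradeca-4,8,11,13-tetraenal
Conditions: i-Bu2AlH (1.05 equiv), CH2Cl2, −78 °C; MeOH, then aq. potassium sodium tartrate
Reagents that add atoms: none
Why: Partial ester reduction: the tetrahedral aluminium hemiacetal is stable at −78 °C and collapses to the aldehyde only on work-up, and the alkenes and the allylsilane are inert to i-Bu2AlH at this temperature.

Step 8
Reactants: 11 (4E,8Z,11E)-4,12-dimethyl-8-[(trimethylsilyl)methyl]tetradeca-4,8,11,13-tetraenal
Product: 13 ethyl (6E,10Z,13E)-2-diazo-6,14-dimethyl-3-oxo-10-[(trimethylsilyl)methyl]hexadeca-6,10,13,15-tetraenoate, via diazo aldol adduct 12 (not isolated)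
Conditions: ethyl diazoacetate, DBU (cat.), DMSO, rt; then IBX, rt
Reagents that add atoms: ethyl diazoacetate CCOC(=O)C=[N+]=[N-]
Why: DBU-catalysed aldol-type addition of ethyl diazoacetate to the aldehyde followed by IBX oxidation of the carbinol in the same pot is a known one-pot route to α-diazo-β-keto esters, and the transient carbinol centre disappears.

Step 9
Reactants: 13 ethyl (6E,10Z,13E)-2-diazo-6,14-dimethyl-3-oxo-10-[(trimethylsilyl)methyl]hexadeca-6,10,13,15-tetraenoate
Product: 14 ethyl (1S,5S,6S)-5-methyl-6-{(3Z,6E)-7-methyl-3-[(trimethylsilyl)methyl]nona-3,6,8-trien-1-yl}-2-oxobicyclo[3.1.0]hexane-1-carboxylate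
Conditions: [Cu(MeCN)4]PF6 (5 mol %), 2,2'-(propane-2,2-diyl)bis(4-tert-butyl-4,5-dihydrooxazole) (6 mol %, antipode giving the 1S,5S,6S product), toluene, 50 °C, slow addition of 13
Reagents that add atoms: none
Why: Intramolecular cyclopropanation by a copper carbene from an α-diazo-β-keto ester: the three-atom tether directs the carbene to the C10=C5 alkene only, suprafacial addition turns the E geometry into the relative configuration (methyl, ester and chain on one face), and the chiral bis(oxazoline) ligand chooses the alkene face and thereby sets C5 together with the temporary centres C4 and C10.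

Step 10
Reactants: 14 ethyl (1S,5S,6S)-5-methyl-6-{(3Z,6E)-7-methyl-3-[(trimethylsilyl)methyl]nona-3,6,8-trien-1-yl}-2-oxobicyclo[3.1.0]hexane-1-carboxylate
Product: 16 ethyl ent-3-oxo-18-norlabda-8(17),12E,14-trien-19-oate (trans-decalin β-keto ester; C4 enolisable), via silyl enol ether 15 (not isolated)
Conditions: TMSOTf (0.2 equiv), 2,6-di-tert-butyl-4-methylpyridine (0.3 equiv), CH2Cl2, −78 → −20 °C; then 1 M HCl, THF, 0 °C
Reagents that add atoms: none
Why: Proposed new method: silylation of the C3 carbonyl oxygen by TMSOTf polarises the keto-ester-activated cyclopropane so that the zero-bridge bond C4–C10 breaks towards its tertiary end, the five-membered ring C4–C3–C2–C1–C10 takes up the apex carbon C5 and becomes six-membered ring A (as its C3 silyl enol ether), C9 of the allylsilane binds to C10, and the β-silyl cation at C8 hands Me3Si+ back to triflate, which leaves the C8=C17 methylene and regenerates the catalyst, so that the whole event is an isomerisation in which Me3Si moves from C17 to O3. The closest known reaction types are the acid-induced ring enlargement of 5-alkylbicyclo[3.1.0]hexan-2-ones to cyclohexenones, olefin participation in the Lewis-acid opening of acylcyclopropanes, the opening of donor–acceptor cyclopropanes at the more substituted carbon, and allylsilane-terminated (Hosomi–Sakurai type) cation–olefin cyclisation to exocyclic methylene groups. Ring A is not closed but enlarged from five to six atoms, and ring B closes in a 6-endo-trig mode at C8=C9 (exo-tet at C10) through a chair. C10 is set by inversion, because C9 enters anti to the departing C4, which puts the C20 methyl group anti to H5 and so gives the trans-decalin (a free cation would be taken in the same chair sense under control of C5), C9 is set by the alkene geometry (C7 and C11 trans), which places the side chain equatorial and H9 anti to C20, and C5 is carried over unchanged. The step needs cleavage of C4–C10 and not of C4–C5, and capture by the allylsilane and not by the diene, by an ester oxygen or by proton loss: only C10 is tertiary, only C10 can be reached by C9 through a six-membered chair, the allylsilane is by far the strongest π-nucleophile present, and the hindered pyridine removes the TfOH that would cause protodesilylation.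

Step 11
Reactants: 16 ethyl ent-3-oxo-18-norlabda-8(17),12E,14-trien-19-oate
Product: 17 ethyl ent-18-hydroxy-3-oxolabda-8(17),12E,14-trien-19-oate (CO2Et axial and cis to C20, CH2OH equatorial)
Conditions: 37 % aq. HCHO (excess), KHCO3, THF, rt
Reagents that add atoms: formaldehyde C=O
Why: Base-catalysed aldol addition (hydroxymethylation) of the β-keto ester to formaldehyde makes C4 quaternary, with attack expected anti to the axial C20 methyl group (CH2OH equatorial), although either C4 epimer serves because C4 stops being a stereocentre in step 14.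

Step 12
Reactants: 17 ethyl ent-18-hydroxy-3-oxolabda-8(17),12E,14-trien-19-oate
Product: 18 3-tosylhydrazone of 17
Conditions: TsNHNH2, PPTS (cat.), EtOH, 50 °C
Reagents that add atoms: 4-methylbenzenesulfonohydrazide Cc1ccc(cc1)S(=O)(=O)NN
Why: Acid-catalysed condensation of the ketone with tosylhydrazide, which is known to work for 3-ketones flanked by a quaternary C4, proceeds under near-neutral conditions that should not trigger retro-aldol loss of formaldehyde.

Step 13
Reactants: 18 3-tosylhydrazone of 17
Product: 20 ethyl ent-18-hydroxylabda-8(17),12E,14-trien-19-oate, via borylated tosylhydrazine 19 (not isolated)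
Conditions: catecholborane (excess), CHCl3, −10 °C → rt; then NaOAc·3H2O, reflux
Reagents that add atoms: none
Why: Tosylhydrazone reduction: catecholborane adds hydride to C=N, acetate then triggers loss of sulfinate and the diazene loses N2 to leave CH2 at C3, conditions that spare the ester, the isolated alkene and the diene.

Step 14
Reactants: 20 ethyl ent-18-hydroxylabda-8(17),12E,14-trien-19-oate
Product: 21 ent-labda-8(17),12E,14-triene-18,19-diol
Conditions: LiAlH4, THF, 0 °C → reflux; aqueous NaOH work-up
Reagents that add atoms: none
Why: LiAlH4 reduction of the hindered axial ester gives the second CH2OH group, which makes the two arms at C4 identical, and the unactivated alkenes and the diene are inert.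

Step 15
Reactants: 21 ent-labda-8(17),12E,14-triene-18,19-diol
Product: 22 ent-labda-8(17),12E,14-triene-18,19-diyl diacetate (5S,9R,10S; target)
Conditions: Ac2O, pyridine, DMAP (cat.), CH2Cl2, rt
Reagents that add atoms: acetic anhydride CC(=O)OC(C)=O
Why: DMAP-catalysed acylation of the two neopentyl primary alcohols with acetic anhydride gives the diacetate without touching any stereocentre.

## Compound list
1 | pent-4-yn-1-ol | C#CCCCO | starting material
2 | pent-4-ynal | C#CCCC=O | intermediate
3 | (±)-2-methylhept-1-en-6-yn-3-ol | C=C(C)C(O)CCC#C | intermediate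
4 | 3-[(1-methoxyethenyl)oxy]-2-methylhept-1-en-6-yne (mixed ketene acetal, racemic) | C=C(OC)OC(CCC#C)C(C)=C | intermediate
5 | methyl (4E)-4-methylnon-4-en-8-ynoate | COC(=O)CC/C(C)=C/CCC#C | intermediate
6 | (2E)-3-methylpent-2-en-4-yn-1-ol | C#C/C(C)=C/CO | starting material
7 | (2E)-3-methylpenta-2,4-dien-1-ol | C=C/C(C)=C/CO | intermediate
8 | (3E)-5-bromo-3-methylpenta-1,3-diene | C=C/C(C)=C/CBr | intermediate
9 | alkenylcopper from syn addition to 5 (Cu and CH2SiMe3 cis; magnesium halide not drawn) | COC(=O)CC/C(C)=C/CC/C(C[Si](C)(C)C)=C/[Cu] | intermediate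
10 | methyl (4E,8Z,11E)-4,12-dimethyl-8-[(trimethylsilyl)methyl]tetradeca-4,8,11,13-tetraenoate | COC(=O)CC/C(C)=C/CC/C(C[Si](C)(C)C)=C/C/C=C(C)/C=C | intermediate
11 | (4E,8Z,11E)-4,12-dimethyl-8-[(trimethylsilyl)methyl]tetradeca-4,8,11,13-tetraenal | O=CCC/C(C)=C/CC/C(C[Si](C)(C)C)=C/C/C=C(C)/C=C | intermediate
12 | ethyl (6E,10Z,13E)-2-diazo-3-hydroxy-6,14-dimethyl-10-[(trimethylsilyl)methyl]hexadeca-6,10,13,15-tetraenoate (racemic at the carbinol) | CCOC(=O)C(=[N+]=[N-])C(O)CC/C(C)=C/CC/C(C[Si](C)(C)C)=C/C/C=C(C)/C=C | intermediate
13 | ethyl (6E,10Z,13E)-2-diazo-6,14-dimethyl-3-oxo-10-[(trimethylsilyl)methyl]hexadeca-6,10,13,15-tetraenoate | CCOC(=O)C(=[N+]=[N-])C(=O)CC/C(C)=C/CC/C(C[Si](C)(C)C)=C/C/C=C(C)/C=C | intermediate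
14 | ethyl (1S,5S,6S)-5-methyl-6-{(3Z,6E)-7-methyl-3-[(trimethylsilyl)methyl]nona-3,6,8-trien-1-yl}-2-oxobicyclo[3.1.0]hexane-1-carboxylate | CCOC(=O)[C@]12C(=O)CC[C@@]1(C)[C@@H]2CC/C(C[Si](C)(C)C)=C/C/C=C(C)/C=C | intermediate
15 | ethyl ent-3-(trimethylsilyloxy)-18-norlabda-3,8(17),12E,14-tetraen-19-oate | C=C/C(C)=C/C[C@@H]1C(=C)CC[C@@H]2C(C(=O)OCC)=C(O[Si](C)(C)C)CC[C@@]12C | intermediate
16 | ethyl ent-3-oxo-18-norlabda-8(17),12E,14-trien-19-oate (C4 enolisable, not assigned) | C=C/C(C)=C/C[C@@H]1C(=C)CC[C@@H]2C(C(=O)OCC)C(=O)CC[C@@]12C | intermediate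
17 | ethyl ent-18-hydroxy-3-oxolabda-8(17),12E,14-trien-19-oate (axial ester) | C=C/C(C)=C/C[C@@H]1C(=C)CC[C@@H]2[C@](CO)(C(=O)OCC)C(=O)CC[C@@]12C | intermediate
18 | 3-tosylhydrazone of 17 (C=N geometry immaterial) | C=C/C(C)=C/C[C@@H]1C(=C)CC[C@@H]2[C@](CO)(C(=O)OCC)C(=NNS(=O)(=O)c3ccc(C)cc3)CC[C@@]12C | intermediate
19 | N-boryl, O-boryl tosylhydrazine from 18 (C3 configuration immaterial) | C=C/C(C)=C/C[C@@H]1C(=C)CC[C@@H]2[C@](COB3Oc4ccccc4O3)(C(=O)OCC)C(CC[C@@]12C)N(B3Oc4ccccc4O3)NS(=O)(=O)c3ccc(C)cc3 | intermediate
20 | ethyl ent-18-hydroxylabda-8(17),12E,14-trien-19-oate | C=C/C(C)=C/C[C@@H]1C(=C)CC[C@@H]2[C@](CO)(C(=O)OCC)CCC[C@@]12C | intermediate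
21 | ent-labda-8(17),12E,14-triene-18,19-diol | C=C/C(C)=C/C[C@@H]1C(=C)CC[C@@H]2C(CO)(CO)CCC[C@@]12C | intermediate
22 | ent-labda-8(17),12E,14-triene-18,19-diyl diacetate | C=C/C(C)=C/C[C@@H]1C(=C)CC[C@@H]2C(COC(C)=O)(COC(C)=O)CCC[C@@]12C | target

## Step count and risks
Total step count: 15. Longest linear sequence: 13 (steps 1–3 and 6–15).

**Step 10 (Proposed new method).**
- What may go wrong: cleavage of the outer cyclopropane bond instead of the zero-bridge bond, proton loss from the tertiary centre before C9 arrives, closure of the ester oxygen onto C10, protodesilylation, or stalling of the silyl-transfer turnover.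
- Fallback with known chemistry, separating ring enlargement from ring closure: setting out from 14, stoichiometric TiCl4 (CH2Cl2, −78 °C, short contact, inverse aqueous quench) is used for the known halide opening of doubly activated cyclopropanes at the more substituted carbon. This should give the ring-enlarged tertiary chloride F1.
- In a second operation F1 is re-ionised with catalytic SnCl4 (CH2Cl2, −78 °C). This is the known Lewis-acid tert-alkylation of an allylsilane, here intramolecular, and it closes ring B and comes back to the route at 16.

**Step 6.**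
- What may go wrong: sluggish syn addition of the weakly nucleophilic silylmethylcopper to the alkyne, attack of residual Grignard reagent on the ester, and decomposition or allylic scrambling of the labile dienyl bromide during capture.
- Fallback without carbocupration: setting out from 5, bromoboration of the terminal alkyne with B-bromo-9-borabicyclo[3.3.1]nonane (CH2Cl2, 0 °C; syn addition, bromine at the internal carbon) should give the bromoalkenylborane F2.
- Negishi coupling of its C–Br bond with Me3SiCH2ZnCl (Pd(PPh3)4, THF) proceeds with retention and gives the silylmethyl alkenylborane F3.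
- Suzuki–Miyaura coupling of the C–B bond of F3 with 8 (Pd(PPh3)4, aq. NaOH, THF) comes back to the route at 10.

**Step 9.**
- What may go wrong: insufficient facial selectivity of the copper carbene on the trisubstituted alkene, carbene dimerisation, or reaction at the remote alkenes.
- Fallback by resolution instead of asymmetric catalysis: setting out from 13, achiral Rh2(OAc)4 (CH2Cl2, reflux, slow addition) should give the racemate, which is 14 together with its mirror image F4.
- The two are separated by preparative chromatography on a chiral stationary phase. The route is re-entered at 14.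

## Further compounds
F1 | step 10 | ethyl 5-chloro-5-methyl-6-{(3Z,6E)-7-methyl-3-[(trimethylsilyl)methyl]nona-3,6,8-trien-1-yl}-2-oxocyclohexane-1-carboxylate (ring-enlarged tertiary chloride; ester-bearing carbon enolisable) | CCOC(=O)C1C(=O)CC[C@@](C)(Cl)[C@@H]1CC/C(C[Si](C)(C)C)=C/C/C=C(C)/C=C
F2 | step 6 | methyl (4E,8Z)-9-(9-borabicyclo[3.3.1]nonan-9-yl)-8-bromo-4-methylnona-4,8-dienoate | COC(=O)CC/C(C)=C/CC/C(Br)=C/B1C2CCCC1CCC2
F3 | step 6 | methyl (4E,8Z)-9-(9-borabicyclo[3.3.1]nonan-9-yl)-4-methyl-8-[(trimethylsilyl)methyl]nona-4,8-dienoate | COC(=O)CC/C(C)=C/CC/C(C[Si](C)(C)C)=C/B1C2CCCC1CCC2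
F4 | step 9 | ethyl (1R,5R,6R)-5-methyl-6-{(3Z,6E)-7-methyl-3-[(trimethylsilyl)methyl]nona-3,6,8-trien-1-yl}-2-oxobicyclo[3.1.0]hexane-1-carboxylate | CCOC(=O)[C@@]12C(=O)CC[C@]1(C)[C@H]2CC/C(C[Si](C)(C)C)=C/C/C=C(C)/C=C
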